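**The flask.** If you want the end of this flask, test first whether its solution can take up the whole charge of solid substrate.

solid substrate 0.050 M; second substrate 0.100 M (in portions, 3); gas 2.2 mM (held); time 25 min; the portions of second substrate follow each other after 10 s, the first at the start

    gas ⇌ reagent, rate k1*(csat - [reagent]) (k1 = 3.20 /s, csat = 2.2 mM)
    starting material + reagent ⇌ target (K2 = 568 /M, k2 = 164 /M/s)
    solid substrate ⇌ starting material, rate k3*(cs3 - [starting material]) while solid is left; crystals form when [starting material] > cs3 (cs3 = 29 mM, k3 = 0.0541 /s)
    second substrate + reagent ⇌ second product (K4 = 280 /M, k4 = 42.3 /M/s)
    2 reagent → homo dimer (k5 = 19.9 /M/s)

- a step written with two of one species runs at k times the square of its concentration and takes two of it each time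
- solid substrate is a solid; its amount is given per volume of the solution
- at the start none of reagent is dissolved
- at the start none of the solid substrate is in solution
- what has only dissolved of solid substrate counts as not reacted
- the reaction counts as stopped when no species that holds the solid substrate changes by six tenths of a point or more over the second half of the time
- starting material means what is dissolved; the solid is not counted in it
- run time (flask): 25 min

1. why nothing more happens at 25 min, or that something still does (for what has run out or reacted, a solid counts together with what of it has only dissolved) (all of the solid substrate has reacted / it is still moving / forward and back rates have come level)
2. part of the solid substrate that has turned into other species by 25 min (what has only dissolved does not count)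
3. the target standing at 25 min, as a percentage of the solid substrate charged
4. the starting material standing at 25 min, as a percentage of the solid substrate charged

**Main step.** Begin with the step to target, with reagent at saturation and the solid already dissolved. At level, target over starting material equals K2 times the reagent, 1.25, so starting material keeps 44.5% of the charge.

**The leak.** Add the homo dimer. It takes reagent steadily and the gas replaces it, so reagent sits below saturation by the leak rate over the transfer coefficient, at 2.14 mM. The starting material's share rises to 45.1%, more than the 44.5% above, which leaves 54.9% as target.

**Second substrate.** Add its portions. Once its step is level, 62.5% of its own charge stays unbound, and a level step draws no net reagent, so keep the shares as they are.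

**The solid.** Now look for the crossing. Solubility allows starting material 58.0% of this flask's charge, and the level asks for less, 45.1%. Multiply the solubility by one plus the ratio at the leak's reagent level to get 0.0642 M, and call this the ceiling charge: the most solid substrate that dissolves whole. At this reagent level and given time to dissolve, a charge below it takes the shares above, and a charge above it holds starting material at solubility with solid remaining. This flask's charge is 77.8% of the ceiling. Dissolving at k3 times the gap to solubility, with starting material at its share of what has dissolved, takes about 1.03 min, far short of the run. So expect forward and back rates level, with 54.9% converted to target and 45.1% standing as starting material.

**The result.** The forecast gives forward and back rates have come level, 54.9% converted, 54.9% target and 45.1% starting material, since “all the solid dissolves within a few minutes”. The simulation of the flask gives forward and back rates have come level, with 54.9% converted, 54.9% target and 45.1% starting material, and its solid substrate has finished dissolving by 2.50 min, with the charge below the ceiling of 0.0642 M. The neighbour flask's 0.12 M stands above that ceiling, which puts 24.2% of its charge as starting material and 29.4% as target, and that flask stands at 24.2% and 29.4%, with 46.4% still solid.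

The constants used here were chosen freely.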